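A small charge of free catalyst gives you little left-handed product: east, with 4 mM in all, reads 3.9% after 50.0 h, and west, with 70 mM, reads 24.9% at that time.

all flasks: left-handed substrate 0.13 M; right-handed substrate 0.13 M

|  | partner | free catalyst | remark | time |
|---|---|---|---|---|
| east | 0.26 M | 4 mM (in portions, 3) | run made earlier; portions every 30 h |  |
| west | 0.26 M | 70 mM (in portions, 3) | run made earlier; portions every 30 h |  |
| alder | 0.260 M | 12 mM (in portions, 3) | the portions of free catalyst follow each other after 30 h, the first at the start | 4.0 d |
| cedar | 0.260 M | 60 mM (in portions, 3) | the portions of free catalyst follow each other after 30 h, the first at the start | 4.0 d |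
| ash | 0.260 M | 80 mM (in portions, 3) | the portions of free catalyst follow each other after 30 h, the first at the start | 4.0 d |
| maple | 0.260 M | 5.0 mM (in portions, 3) | the portions of free catalyst follow each other after 30 h, the first at the start | 4.0 d |
| larch | 0.260 M | 20 mM (in portions, 3) | the portions of free catalyst follow each other after 30 h, the first at the start | 4.0 d |

- east (time / h: left-handed product / %, left-handed substrate / %): 6.00: 0, 48.7; 15.0: 1.5, 49.3; 20.0: 0.7, 48.3; 30.0: 1.7, 47.7; 40.0: 3.4, 47.7; 50.0: 3.9, 45.9
- west (time / h: left-handed product / %, left-handed substrate / %): 4.00: 3.8, 46.0; 6.00: 5.9, 44.1; 8.00: 7.0, 42.5; 15.0: 11.0, 40.0; 20.0: 12.9, 37.4; 30.0: 16.8, 35.7; 50.0: 24.9, 27.6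

(scatter of a reading: 0.5 percentage points)

- free catalyst is single-handed; left-handed substrate and right-handed substrate are mirror images of each other, charged as a racemate, each of them at the stated concentration

1. all flasks from highest to lowest amount of left-handed product, in percent of the left-handed substrate and right-handed substrate together charged, at 4.0 d (alder / cedar / ash / maple / larch)
2. the amount of left-handed product, in percent of the left-handed substrate and right-handed substrate together charged of the flask you put first, at 4.0 d
3. the amount of left-handed product, in percent of the left-handed substrate and right-handed substrate together charged of the flask you put last, at 4.0 d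

Start by treating the catalyst as you would an enzyme, and compare the flasks by catalyst dose: the sum, over the portions, of portion size times the hours it has stood. Once every portion is in, this is the whole charge times the elapsed time less one interval, so maple receives 330 mM·h. Selwyn's test asks whether equal doses give equal product. East at 50.0 h has 93.3 mM·h, west at 4.00 h has 93.3 mM·h, and they read 3.9% and 3.8%, with a scatter of 0.5 percentage points. So I take west's readings as the curve of product against dose. Maple's dose equals west at 14.1 h, and interpolating between west's readings gives 10.5%.

The objection is that the test covers one low dose. If catalyst is lost faster at a large charge, maple may stand above west's curve, so I take that figure as the low side.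

A second objection concerns ash, whose dose of 5280 mM·h lies beyond west's last 1630 mM·h. Treat the left-handed substrate as pseudo-first-order in dose, and carry on its fall between west's last two readings, where west had reached 700 mM·h and then 1630 mM·h. That gives ash 42.4%. West's fall per dose read smaller there than over its earlier readings, so I expect this figure to run high. Cedar by the same rule gets 38.0%, and I keep the order of the doses.

The forecast gives ash > cedar > larch > alder > maple, on the ground that “More catalyst always gives more product”, with 39% first and 10% last. Its top is lower than my figure for ash, and its low is lower than my figure for maple.

The flasks give ash > cedar > larch > alder > maple, with ash at 35.4% and maple at 11.7%.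

    2 free catalyst → spent catalyst (k = 1.23 M⁻¹ h⁻¹)
    left-handed substrate ⇌ right-handed substrate (k = 0.0386 h⁻¹)
    partner + free catalyst + left-handed substrate → free catalyst + left-handed product (k = 4.28 M⁻² h⁻¹)
    partner + free catalyst + right-handed substrate → free catalyst + right-handed product (k = 2.57 M⁻² h⁻¹)

Maple stands 1.2 points above my figure from west's curve, and at 4.00 d it holds 61.5% of its catalyst free and 38.5% as spent catalyst. Now take maple's neighbour with [free catalyst] charged at 2.00 mM. Its dose is 132 mM·h, which equals west at 5.66 h, and interpolating between west's 3.8% and 5.9% gives 5.54%. That neighbour ends with 79.6% of its catalyst free and 5.95% of left-handed product.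

(The earlier runs and the new flask come from a simulation on assumed constants, noise included.)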